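## Structural features

The target is the 4',7'',4'''-trimethyl ether of the 6,8''-linked biflavone agathisflavone. Unit 1 is an acacetin skeleton substituted at C6: carbocyclic ring A (C4a–C8a) with free 5-OH and 7-OH, γ-pyrone ring C, and 4-methoxyphenyl ring B. Unit 2 (double-primed atoms) is a 5''-hydroxy-7''-methoxy-2''-(4-methoxyphenyl)chromone substituted at C8''. The units share only the C6–C8'' bond, and all four ortho carbons carry oxygen (C5–OH, C7–OH, C7''–OMe, C8a''–O1''). This makes it a tetra-ortho-substituted, electron-rich biaryl axis, which is the only stereogenic element (there is no stereocentre) and is not specified. Both A rings are phloroglucinol rings in which C6 and C8 differ only in their relation to the pyrone oxygen, and hot acid interconverts the two series by Wessely–Moser ring opening, so "C6 on one half, C8'' on the other" is a true regiochemical problem. In addition, 7-OH must stay free while the nearly equivalent 7''-O is methylated, which rules out late methylation; the fragile groups are the γ-pyrone rings (nucleophilic base), the aryl methyl ethers (strong acids) and the free phloroglucinol ring A of unit 1 (oxidants). The key step exploits the position of C6 of ring A of unit 1 between C5–OH and C7–OH: C5–C6–C7 is the bis-enol of a 2-aryl-1,3-diketone, and ring A is an aromatised cyclic triketide. Cutting C5–C6 and hanging C5 on the C7 oxygen gives an isomeric 2-pyrone in which the axis is only a CH2–aryl bond, O1 is already fixed para to it, and both hydroxyls are masked in a lactone. The real difficulty is to create the hindered unsymmetrical axis, its 6/8'' regiochemistry and the OH/OMe pattern together.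

## Logic of the disconnections

**14 to 13.** The O5''–CH3 bond is added retrosynthetically (forward: one O–C bond is cut). A methyl ether on O5'' is what steers electrophilic substitution of unit 2 to C8'' earlier on, and it is the only one of the four methyl ethers that lies peri to a carbonyl. The gain is a permethylated unit 2 and no protecting group anywhere. The forward cleavage must be chelation-controlled and free of hot protic acid, which would open ring C of unit 1 and scramble the 6-linkage.

**13 to 10 (key).** The C5–C6 bond of ring A of unit 1 is cut, and C5 is re-attached to the oxygen on C7, so ring A becomes a 2-pyrone fused to the intact ring C.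
- In one sentence: ring A of unit 1 is made last, by base-induced isomerisation of 10.
- The gain is large. The tetra-ortho-substituted axis shrinks to an sp3–sp2 CH2–C8'' bond, and the stereogenic element disappears.
- The two free hydroxyls are stored as lactone carbonyl and lactone oxygen.
- The 6-versus-8 question is answered in advance, because O1 already sits in a closed ring.
- The forward step must C-acylate a hindered benzylic carbon, must not use C8 as the nucleophile, and must leave ring C closed.

**10 to 6 and 8 (through 9).** The CH2–C8'' bond is cut. This splits the molecule into two halves of equal size, and only one of the two carbons joined is di-ortho-substituted. The forward coupling must run in a neutral, non-nucleophilic medium, since the lactone, the γ-pyrone and the acidic CH2 of 10 are all base-sensitive.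

**6 to 5.** The C–Br bond is cut. The 7-methyl group is the only allylic C–H position, so no directing group is needed. The forward step must favour the radical chain over ionic ring substitution.

**5 to 3 (through 4).** The O1–C2 bond is cut and C2–C3 is saturated. At this stage the pyrone carries a single hydroxyl, so ring C can close in one direction only. The forward step needs an oxidative cyclisation that spares the 7-methyl group.

**3 to 1 and 2.** The Cα=Cβ bond of the enone is cut, which leads to two bulk chemicals. The forward condensation must take place at the acetyl methyl and not at the 6-methyl group of 1.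

**8 to 7.** The C8''–I bond is cut, which leads to a commercial flavone. The forward iodination must choose C8'' over C6'' and C3''.

## Other disconnections considered

**Alternative 1:** the first plan that comes to mind cuts C6–C8'' between two finished flavones. The forward key step is a Suzuki–Miyaura coupling of 5,7-bis(benzyloxy)-6-iodo-4'-methoxyflavone A1 with 5,7,4'-trimethoxyflavone-8-boronic acid A2. This gives the protected biflavone A3, which is then hydrogenolysed and 5''-O-demethylated.
- The hardest bond would be made in the most hindered way. Both carbons on palladium are di-ortho-oxygenated, so transmetalation and reductive elimination should be slow.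
- A2 is a 2,6-dialkoxyarylboron species, which should protodeboronate under the base it needs.
- A1 costs three steps of protection and directed iodination plus a deprotection.
- The plan is therefore longer and its risk does not buy simplicity.

**Alternative 2:** this cuts the same bond as a biomimetic or anodic dehydrogenative cross-coupling of acacetin A4 with 5-hydroxy-7,4'-dimethoxyflavone A5, giving 14 directly.
- It is one step, but nothing in the structures secures selectivity.
- Both partners are chelated, electron-poor phenols of similar oxidation potential, so homo- and cross-coupling should compete.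
- The radical from A4 is delocalised over C6 and C8.
- The only free hydroxyl of A5 directs to its ortho carbon C6'' rather than to C8''.
- C–O coupling and over-oxidation of the more electron-rich product are further channels.

**Alternative 3:** this cuts C6–C8'' inside a temporary ether bridge. The mixed formaldehyde acetal A6 links O5 of 7-O-benzyl-6-iodoacacetin to 3,5-dimethoxyphenol. An intramolecular palladium-catalysed direct arylation would close it to the dibenzo[d,f][1,3]dioxepine A7.
- The bridge does fix the positions: O5 has only C6 as ortho carbon, and the phenol ring is symmetric.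
- However, the aryl–aryl bond is still formed at palladium between two di-ortho-substituted carbons, through a seven-membered ring.
- The chelated 5-OH must first be alkylated, and O7 needs a protecting group.
- After bridge cleavage, the whole pyrone of unit 2 must be built (regioselective acylation, condensation, cyclisation) in the presence of unit 1.
- The step count would be roughly double that of the chosen plan.

Key step: step 6

Assumption: the SMILES carries no descriptor for the C6–C8'' axis, so the target is taken as configurationally unspecified and the route delivers the racemic axis.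

## Steps

**Step 1**
Reactants: 1 dehydroacetic acid (3-acetyl-4-hydroxy-6-methyl-2H-pyran-2-one); 2 4-methoxybenzaldehyde
Product: 3 (E)-4-hydroxy-3-[3-(4-methoxyphenyl)prop-2-enoyl]-6-methyl-2H-pyran-2-one
Conditions: piperidine (cat.), CHCl3, reflux, Dean–Stark
Reagents that add atoms: none
Why: Amine-catalysed Claisen–Schmidt condensation; the acetyl CH3 of 1 is activated by the chelated tricarbonyl array and should react before the 6-methyl group, and conjugation with the anisyl ring gives the E-alkene.

**Step 2**
Reactants: 3 (E)-4-hydroxy-3-[3-(4-methoxyphenyl)prop-2-enoyl]-6-methyl-2H-pyran-2-one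
Product: 5 2-(4-methoxyphenyl)-7-methyl-4H,5H-pyrano[4,3-b]pyran-4,5-dione, via dihydropyranopyrandione 4 (not isolated)
Conditions: I2 (10 mol %), DMSO, 120 °C
Reagents that add atoms: none
Why: Iodine/DMSO oxidative cyclisation of an o-hydroxychalcone-type enone: 6-endo-trig oxa-Michael addition of the only hydroxyl gives racemic 4, α-iodination and loss of HI give the γ-pyrone, and DMSO reoxidises HI. The later 5-OH and 7-OH are still tied up as lactone carbonyl and lactone oxygen, so ring C can close in one direction only, which fixes O1 para to the future axis.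

**Step 3**
Reactants: 5 2-(4-methoxyphenyl)-7-methyl-4H,5H-pyrano[4,3-b]pyran-4,5-dione
Product: 6 7-(bromomethyl)-2-(4-methoxyphenyl)-4H,5H-pyrano[4,3-b]pyran-4,5-dione
Conditions: NBS (1.05 equiv), AIBN (cat.), PhCF3, reflux
Reagents that add atoms: N-bromosuccinimide, O=C1CCC(=O)N1Br
Why: Wohl–Ziegler bromination; the 7-methyl group is the only allylic C–H position and gives a radical delocalised over the 2-pyrone, as in the known side-chain bromination of 4-methoxy-6-methyl-2-pyrone. The non-polar medium should suppress ionic attack at C8, C3 and ring B.

**Step 4**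
Reactants: 7 5,7,4'-trimethoxyflavone (5,7-dimethoxy-2-(4-methoxyphenyl)-4H-chromen-4-one)
Product: 8 8-iodo-5,7,4'-trimethoxyflavone
Conditions: NIS (1.1 equiv), CF3CO2H (cat.), MeCN, 0 °C to rt
Reagents that add atoms: N-iodosuccinimide, O=C1CCC(=O)N1I
Why: Electrophilic aromatic iodination; in 5,7-dialkoxyflavones C8 (between 7-OMe and the tied-back ring oxygen, para to 5-OMe) is more accessible than C6 (between two freely rotating methoxy groups). The absence of a free 5-OH removes the ortho direction to C6.

**Step 5**
Reactants: 6 7-(bromomethyl)-2-(4-methoxyphenyl)-4H,5H-pyrano[4,3-b]pyran-4,5-dione; 8 8-iodo-5,7,4'-trimethoxyflavone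
Product: 10 7-{[5,7-dimethoxy-2-(4-methoxyphenyl)-4-oxo-4H-chromen-8-yl]methyl}-2-(4-methoxyphenyl)-4H,5H-pyrano[4,3-b]pyran-4,5-dione, via pyranylmethylzinc bromide 9 (not isolated)
Conditions: 6, Zn dust, LiCl, THF, 0 °C; decant; then 8, Pd(OAc)2 (cat.), SPhos (cat.), THF, 50 °C
Reagents that add atoms: none
Why: Zinc should insert readily into the activated heterobenzylic C–Br bond to give 9, and a Negishi sp3–sp2 coupling follows (oxidative addition of zerovalent palladium/SPhos to hindered 8, transfer of an unhindered primary carbon, reductive elimination at the CH2 terminus that keeps the pyrone conjugated). The medium is neutral and non-nucleophilic, so the lactone, both γ-pyrones and the acidic CH2 of 10 should survive, and only one of the joined carbons is di-ortho-substituted.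

**Step 6**
Reactants: 10 7-{[5,7-dimethoxy-2-(4-methoxyphenyl)-4-oxo-4H-chromen-8-yl]methyl}-2-(4-methoxyphenyl)-4H,5H-pyrano[4,3-b]pyran-4,5-dione
Product: 13 5,7-dihydroxy-4',5'',7'',4'''-tetramethoxy-6,8''-biflavone, via ring-opened acylketene 11 (not isolated), via chromenetrione 12 (not isolated)
Conditions: KOt-Bu (3 equiv), THF (0.01 M), argon, 0 to 60 °C; then 1 M HCl
Reagents that add atoms: none
Why: Proposed new method: KOt-Bu removes a proton from the CH2 of 10, which is benzylic and doubly vinylogous to the C5 lactone and C4 ketone carbonyls, and the lactone dienolate expels the enol oxygen O6 (E1cB-type, formally a retro-6π opening) to give the enolate of acylketene 11; addition of tert-butoxide to C5 would feed the same closure. After rotation about C7–C8 the benzylic enolate carbon (future C6) attacks C5, an sp-hybridised and therefore minimally demanding electrophile, to give trione 12, whose enolisation to the bis-phenoxide of 13 is irreversible, whereas O-acylation only regenerates 10. The closest known reaction types are the alkoxide-induced rearrangement of 3-benzylidenephthalides to 2-arylindane-1,3-diones, the base-induced conversion of 4-methoxy-6-methyl-2-pyrone into 5-methoxyresorcinol, and the biomimetic pyrone-to-acylphloroglucinol Claisen cyclisations; none has been shown on a γ-pyrone-fused 2-pyrone or used to create a biaryl axis. One ring is closed, carbocyclic ring A of unit 1, through the C5–C6 bond in a Dieckmann-type 6-(enolendo)-exo closure (equivalently a 6π closure of an oxido-dienylketene), while the 2-pyrone ring is opened. C6 of 12 is a transient stereocentre erased on aromatisation, and since nothing in 10 is chiral the new C6–C8'' axis forms as a racemate. The step needs C- over O-acylation, C6 over C8 as the nucleophile, and an intact ring C: the first is settled by aromatisation, the second by ring size (attack from C8 would need a four-membered ring), and the third by a bulky base under anhydrous conditions that should not add to the electrophilic C8a. Because ring C was closed before ring A existed, O1 ends para and the two new hydroxyls ortho to the axis, so the 6-linkage and the free 5-OH and 7-OH arise without protecting groups. High dilution and the shielding of the carbanion by the di-ortho-substituted aryl group should hold back intermolecular Michael addition.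

**Step 7**
Reactants: 13 5,7-dihydroxy-4',5'',7'',4'''-tetramethoxy-6,8''-biflavone
Product: 14 5,7,5''-trihydroxy-4',7'',4'''-trimethoxy-6,8''-biflavone (target, CNP0146326.0)
Conditions: BCl3 (5 equiv), CH2Cl2, −78 to 0 °C; then H2O
Reagents that add atoms: none
Why: Chelation-controlled aryl methyl ether cleavage: BCl3 binds between C4''=O and the peri 5''-OMe oxygen and chloride removes that methyl group only, since 7''-OMe and both anisyl ethers have no neighbouring carbonyl. The free 5-OH and 7-OH only consume reagent as borates that hydrolyse on work-up, and the low temperature without hot protic acid avoids Wessely–Moser scrambling of the 6-linkage.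

## Compound list

1 | dehydroacetic acid | CC(=O)C1=C(O)C=C(C)OC1=O | starting material
2 | 4-methoxybenzaldehyde | COc1ccc(C=O)cc1 | starting material
3 | (E)-4-hydroxy-3-[3-(4-methoxyphenyl)prop-2-enoyl]-6-methyl-2H-pyran-2-one | COc1ccc(/C=C/C(=O)C2=C(O)C=C(C)OC2=O)cc1 | intermediate
4 | 2-(4-methoxyphenyl)-7-methyl-2,3-dihydro-4H,5H-pyrano[4,3-b]pyran-4,5-dione (racemic, not isolated) | COc1ccc(cc1)C1CC(=O)C2=C(O1)C=C(C)OC2=O | intermediate
5 | 2-(4-methoxyphenyl)-7-methyl-4H,5H-pyrano[4,3-b]pyran-4,5-dione | COc1ccc(cc1)C1=CC(=O)C2=C(O1)C=C(C)OC2=O | intermediate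
6 | 7-(bromomethyl)-2-(4-methoxyphenyl)-4H,5H-pyrano[4,3-b]pyran-4,5-dione | COc1ccc(cc1)C1=CC(=O)C2=C(O1)C=C(CBr)OC2=O | intermediate
7 | 5,7,4'-trimethoxyflavone | COc1ccc(cc1)-c1cc(=O)c2c(OC)cc(OC)cc2o1 | starting material
8 | 8-iodo-5,7,4'-trimethoxyflavone | COc1ccc(cc1)-c1cc(=O)c2c(OC)cc(OC)c(I)c2o1 | intermediate
9 | {[2-(4-methoxyphenyl)-4,5-dioxo-4H,5H-pyrano[4,3-b]pyran-7-yl]methyl}zinc bromide (not isolated) | COc1ccc(cc1)C1=CC(=O)C2=C(O1)C=C(C[Zn]Br)OC2=O | intermediate
10 | 7-{[5,7-dimethoxy-2-(4-methoxyphenyl)-4-oxo-4H-chromen-8-yl]methyl}-2-(4-methoxyphenyl)-4H,5H-pyrano[4,3-b]pyran-4,5-dione | COc1ccc(cc1)C1=CC(=O)C2=C(O1)C=C(Cc1c(OC)cc(OC)c3c(=O)cc(-c4ccc(OC)cc4)oc13)OC2=O | intermediate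
11 | ring-opened acylketene, drawn in its neutral keto form: (E)-2-[3-(flavon-8-yl)-2-oxopropylidene]-6-(4-methoxyphenyl)-3-(oxomethylidene)-2H-pyran-4(3H)-one (not isolated) | O=C=C1C(=O)C=C(c2ccc(OC)cc2)O/C1=C/C(=O)Cc1c(OC)cc(OC)c2c(=O)cc(-c3ccc(OC)cc3)oc12 | intermediate
12 | 6-[5,7-dimethoxy-2-(4-methoxyphenyl)-4-oxo-4H-chromen-8-yl]-2-(4-methoxyphenyl)-6H-chromene-4,5,7(8H)-trione (racemic at C6, not isolated) | COc1ccc(cc1)C1=CC(=O)C2=C(O1)CC(=O)C(C2=O)c1c(OC)cc(OC)c2c(=O)cc(-c3ccc(OC)cc3)oc12 | intermediate
13 | 5,7-dihydroxy-4',5'',7'',4'''-tetramethoxy-6,8''-biflavone (racemic axis) | COc1ccc(cc1)-c1cc(=O)c2c(O)c(-c3c(OC)cc(OC)c4c(=O)cc(-c5ccc(OC)cc5)oc34)c(O)cc2o1 | intermediate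
14 | 5,7,5''-trihydroxy-4',7'',4'''-trimethoxy-6,8''-biflavone (racemic axis) | COc1ccc(-c2cc(=O)c3c(O)c(-c4c(OC)cc(O)c5c(=O)cc(-c6ccc(OC)cc6)oc45)c(O)cc3o2)cc1 | target

## Step count and least certain steps

Total step count: 7. Longest linear sequence: 6 (steps 1, 2, 3, 5, 6, 7); step 4 is the only step of the second branch.

**Step 6 (key step, labelled).**
- The strongly delocalised anion of 10 may resist lactone opening and simply return on quenching.
- It may instead be consumed by intermolecular Michael addition.
- The more serious risk is addition of adventitious hydroxide or of alkoxide at C8a. This would open ring C, remove the regiochemical lock, and allow re-closure toward the 8-linked series.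
- Fallback by known chemistry, setting out from 8 and returning at 13: Miyaura borylation of 8 (B2pin2, PdCl2(dppf), KOAc, dioxane, 90 °C) gives 5,7,4'-trimethoxyflavone-8-boronic acid pinacol ester F1.
- Commercial acacetin F2 is converted with MOMCl/i-Pr2NEt into 7-O-(methoxymethyl)acacetin F3.
- F3 is iodinated ortho to the free chelated 5-OH with BnMe3NICl2/CaCO3 to give 6-iodo-7-O-(methoxymethyl)acacetin F4.
- F4 is capped with MOMCl/NaH to give 6-iodo-5,7-bis(methoxymethoxy)-4'-methoxyflavone F5.
- Suzuki–Miyaura coupling of F1 and F5 (Pd(OAc)2, SPhos, K3PO4, toluene/H2O, 100 °C) gives the 5,7-bis(methoxymethyl) ether of 13, F6, and HCl/MeOH at 40 °C releases 13.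

**Step 5.**
- Wurtz-type homocoupling may occur during zinc insertion.
- Proton transfer from the acidic CH2 of 10 may quench the organozinc species.
- Reductive elimination may be sluggish from an oxygen-bound or η3-bound palladium dienolate.
- Fallback with reversed polarity under neutral Stille conditions, setting out from 8 and 6 and returning at 10: 8 with (Bu3Sn)2 and Pd(PPh3)4 in toluene at 100 °C gives 8-(tributylstannyl)-5,7,4'-trimethoxyflavone F7. F7 is then coupled with bromide 6 (Pd2(dba)3, AsPh3, CuI, THF/NMP, 60 °C) to give 10.

**Step 3.**
- Hydrogen abstraction from an electron-poor methyl group is slow.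
- Ionic bromination at C8, C3 or ring B and over-bromination of the side chain may therefore compete.
- Fallback without any halide, setting out from 5 and returning at 10: deprotonation of the 7-methyl group (LiHMDS, THF, −78 °C) and transmetalation with ZnCl2 give the pyranylmethylzinc chloride F8. F8 enters the same palladium/SPhos Negishi coupling with 8 to give 10.

**Step 2.**
- The oxa-Michael equilibrium may lie on the side of the strongly chelated open enone.
- Hot I2/DMSO may start a Kornblum-type oxidation of the activated 7-methyl group.
- Fallback by a Baker–Venkataraman sequence, setting out from 1 and returning at 5: 1 with 4-methoxybenzoyl chloride in pyridine gives 3-acetyl-6-methyl-2-oxo-2H-pyran-4-yl 4-methoxybenzoate F9. KOH/pyridine shifts the aroyl group from O to the acetyl carbon to give 4-hydroxy-3-[3-(4-methoxyphenyl)-3-oxopropanoyl]-6-methyl-2H-pyran-2-one F10. H2SO4/AcOH then cyclodehydrates F10 to 5.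

## Further compounds

F1 | step 6 | 5,7,4'-trimethoxyflavone-8-boronic acid pinacol ester | COc1ccc(cc1)-c1cc(=O)c2c(OC)cc(OC)c(B3OC(C)(C)C(C)(C)O3)c2o1
F2 | step 6 | acacetin (5,7-dihydroxy-4'-methoxyflavone, commercial) | COc1ccc(cc1)-c1cc(=O)c2c(O)cc(O)cc2o1
F3 | step 6 | 7-O-(methoxymethyl)acacetin | COCOc1cc(O)c2c(=O)cc(-c3ccc(OC)cc3)oc2c1
F4 | step 6 | 6-iodo-7-O-(methoxymethyl)acacetin | COCOc1cc2oc(-c3ccc(OC)cc3)cc(=O)c2c(O)c1I
F5 | step 6 | 6-iodo-5,7-bis(methoxymethoxy)-4'-methoxyflavone | COCOc1cc2oc(-c3ccc(OC)cc3)cc(=O)c2c(OCOC)c1I
F6 | step 6 | 5,7-bis(methoxymethoxy)-4',5'',7'',4'''-tetramethoxy-6,8''-biflavone | COCOc1cc2oc(-c3ccc(OC)cc3)cc(=O)c2c(OCOC)c1-c1c(OC)cc(OC)c2c(=O)cc(-c3ccc(OC)cc3)oc12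
F7 | step 5 | 8-(tributylstannyl)-5,7,4'-trimethoxyflavone | CCCC[Sn](CCCC)(CCCC)c1c(OC)cc(OC)c2c(=O)cc(-c3ccc(OC)cc3)oc12
F8 | step 3 | {[2-(4-methoxyphenyl)-4,5-dioxo-4H,5H-pyrano[4,3-b]pyran-7-yl]methyl}zinc chloride | COc1ccc(cc1)C1=CC(=O)C2=C(O1)C=C(C[Zn]Cl)OC2=O
F9 | step 2 | 3-acetyl-6-methyl-2-oxo-2H-pyran-4-yl 4-methoxybenzoate | COc1ccc(cc1)C(=O)OC1=C(C(C)=O)C(=O)OC(C)=C1
F10 | step 2 | 4-hydroxy-3-[3-(4-methoxyphenyl)-3-oxopropanoyl]-6-methyl-2H-pyran-2-one | COc1ccc(cc1)C(=O)CC(=O)C1=C(O)C=C(C)OC1=O
A1 | alternative 1 | 5,7-bis(benzyloxy)-6-iodo-4'-methoxyflavone | COc1ccc(cc1)-c1cc(=O)c2c(OCc3ccccc3)c(I)c(OCc3ccccc3)cc2o1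
A2 | alternative 1 | 5,7,4'-trimethoxyflavone-8-boronic acid | COc1ccc(cc1)-c1cc(=O)c2c(OC)cc(OC)c(B(O)O)c2o1
A3 | alternative 1 | 5,7-bis(benzyloxy)-4',5'',7'',4'''-tetramethoxy-6,8''-biflavone | COc1ccc(cc1)-c1cc(=O)c2c(OCc3ccccc3)c(-c3c(OC)cc(OC)c4c(=O)cc(-c5ccc(OC)cc5)oc34)c(OCc3ccccc3)cc2o1
A4 | alternative 2 | acacetin | COc1ccc(cc1)-c1cc(=O)c2c(O)cc(O)cc2o1
A5 | alternative 2 | 5-hydroxy-7,4'-dimethoxyflavone | COc1ccc(cc1)-c1cc(=O)c2c(O)cc(OC)cc2o1
A6 | alternative 3 | 7-(benzyloxy)-5-[(3,5-dimethoxyphenoxy)methoxy]-6-iodo-4'-methoxyflavone | COc1ccc(cc1)-c1cc(=O)c2c(OCOc3cc(OC)cc(OC)c3)c(I)c(OCc3ccccc3)cc2o1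
A7 | alternative 3 | methylene-bridged dibenzo[d,f][1,3]dioxepine formed by C6–aryl closure of A6 | COc1ccc(cc1)-c1cc(=O)c2c3OCOc4cc(OC)cc(OC)c4-c3c(OCc3ccccc3)cc2o1
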